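**Retrosynthetic overview**
1. Target ⇒ 3-bromo-2-(2-bromophenoxy)phenol: the C4 and C6 bromines go on last, para and ortho to the free OH.
2. Phenol OH ⇒ formyl group (Baeyer–Villiger/Dakin-type); the CHO first serves as the SNAr activator.
3. Diaryl ether C–O ⇒ 2-bromophenol + 3-bromo-2-fluorobenzaldehyde (SNAr at the C–F ortho to CHO).
4. No ring is formed: both benzene rings are bought, and the C3 and C2' bromines come with the building blocks.

Assumption: the target has no stereocentre and no configurationally stable axis, so it is achiral and "single enantiomer" means the constitution shown.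

**Step 1**
Reactants: 1 2-bromophenol; 2 3-bromo-2-fluorobenzaldehyde
Product: 3 3-bromo-2-(2-bromophenoxy)benzaldehyde
Conditions: K2CO3 (1.5 equiv), DMAc, 120 °C
Reagents that add atoms: none
Why: Nucleophilic aromatic substitution (SNAr, addition–elimination) in which the phenoxide displaces the fluoride ortho to the formyl group, the aryl bromides being inert without a metal catalyst; no stereocentre is formed.

**Step 2**
Reactants: 3 3-bromo-2-(2-bromophenoxy)benzaldehyde
Product: 5 3-bromo-2-(2-bromophenoxy)phenol, via 3-bromo-2-(2-bromophenoxy)phenyl formate 4 (not isolated)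
Conditions: mCPBA (1.5 equiv), CH2Cl2, rt; then cat. HCl, MeOH, rt
Reagents that add atoms: mCPBA, OOC(=O)c1cccc(Cl)c1
Why: Baeyer–Villiger (Dakin-type) oxidation in which the ring bearing the ortho aryloxy donor migrates in preference to hydrogen to give the formate, which acid methanolysis cleaves to the phenol; no stereocentre is formed.

**Step 3**
Reactants: 5 3-bromo-2-(2-bromophenoxy)phenol
Product: 7 3,4,6-tribromo-2-(2-bromophenoxy)phenol, via 3,4-dibromo-2-(2-bromophenoxy)phenol 6 (not isolated)
Conditions: Br2 (2.05 equiv, added dropwise), AcOH, 15 °C to rt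
Reagents that add atoms: bromine, BrBr
Why: Electrophilic aromatic substitution in which the free OH directs bromine to its para (C4) and only open ortho (C6) positions, the other ortho position carrying the aryloxy group and the 2-bromophenoxy ring being a far less activated aryl ether; no stereocentre is formed.

**Compound list**
1 | 2-bromophenol | Oc1ccccc1Br | starting material
2 | 3-bromo-2-fluorobenzaldehyde | O=Cc1cccc(Br)c1F | starting material
3 | 3-bromo-2-(2-bromophenoxy)benzaldehyde | O=Cc1cccc(Br)c1Oc1ccccc1Br | intermediate
4 | 3-bromo-2-(2-bromophenoxy)phenyl formate | O=COc1cccc(Br)c1Oc1ccccc1Br | intermediate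
5 | 3-bromo-2-(2-bromophenoxy)phenol | Oc1cccc(Br)c1Oc1ccccc1Br | intermediate
6 | 3,4-dibromo-2-(2-bromophenoxy)phenol | Oc1ccc(Br)c(Br)c1Oc1ccccc1Br | intermediate
7 | 3,4,6-tribromo-2-(2-bromophenoxy)phenol | Oc1c(Br)cc(Br)c(Br)c1Oc1ccccc1Br | target

**Total step count:** 3. **Longest linear sequence:** 3 steps (1 + 2 → 3 → 5 → 7).

**Steps most likely to fail** (the route has only three steps, ranked here by risk)

Step 2, Baeyer–Villiger oxidation. The risk is hydrogen migration instead of aryl migration, which would give the benzoic acid, since the ring is slightly deactivated by the meta bromine. The fallback sets out from 1 and comes back to the route at 5. Compound 1 is condensed (K2CO3, DMAc, 120 °C) with commercial 1-(3-bromo-2-fluorophenyl)ethanone (CC(=O)c1cccc(Br)c1F) to give 1-[3-bromo-2-(2-bromophenoxy)phenyl]ethanone F1. A methyl ketone has no formyl hydrogen, so the acid-forming pathway does not exist, and with mCPBA/TFA in CH2Cl2 the aryl group migrates in preference to methyl to give 3-bromo-2-(2-bromophenoxy)phenyl acetate F2. K2CO3 in MeOH then releases 5.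

Step 3, double bromination. The risk is a mixture of mono-, di- and over-brominated products, or attack on the 2-bromophenoxy ring para to the ether oxygen. The fallback sets out from 1 and comes back to the route at 7; the ortho bromine is bought instead of installed. Compound 1 and commercial 3,6-dibromo-2-fluorobenzaldehyde (O=Cc1c(Br)ccc(Br)c1F) give, by SNAr (K2CO3, DMAc, 120 °C), 3,6-dibromo-2-(2-bromophenoxy)benzaldehyde F3. mCPBA in CH2Cl2 followed by cat. HCl/MeOH converts this, through 3,6-dibromo-2-(2-bromophenoxy)phenyl formate F4, into 3,6-dibromo-2-(2-bromophenoxy)phenol F5. A single equivalent of NBS in MeCN at 0 °C then brominates the one remaining activated position, para to the OH, to give 7.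

Step 1, SNAr. The risk is a sluggish reaction, because the fluoride sits between CHO and Br and the nucleophile is an ortho-substituted phenoxide, together with base-induced side reactions of the aldehyde at 120 °C. The fallback sets out from 1 and comes back to the route at 3. Compound 1 is coupled (K2CO3, DMF, 90 °C) with commercial 3-bromo-2-fluorobenzonitrile (N#Cc1cccc(Br)c1F). The small, base-stable nitrile activates the fluoride without the aldehyde side reactions, giving 3-bromo-2-(2-bromophenoxy)benzonitrile F6. DIBAL-H in toluene at −78 °C followed by aqueous HCl hydrolysis then delivers aldehyde 3.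

**Further compounds**
F1 | step 2 | 1-[3-bromo-2-(2-bromophenoxy)phenyl]ethanone | CC(=O)c1cccc(Br)c1Oc1ccccc1Br
F2 | step 2 | 3-bromo-2-(2-bromophenoxy)phenyl acetate | CC(=O)Oc1cccc(Br)c1Oc1ccccc1Br
F3 | step 3 | 3,6-dibromo-2-(2-bromophenoxy)benzaldehyde | O=Cc1c(Br)ccc(Br)c1Oc1ccccc1Br
F4 | step 3 | 3,6-dibromo-2-(2-bromophenoxy)phenyl formate | O=COc1c(Br)ccc(Br)c1Oc1ccccc1Br
F5 | step 3 | 3,6-dibromo-2-(2-bromophenoxy)phenol | Oc1c(Br)ccc(Br)c1Oc1ccccc1Br
F6 | step 1 | 3-bromo-2-(2-bromophenoxy)benzonitrile | N#Cc1cccc(Br)c1Oc1ccccc1Br
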